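Target is counted here as a share of the substrate charged.

| flask | substrate | catalyst | target | time |
|---|---|---|---|---|
| blue | 0.120 M | 0.00600 M |  |  |
| green | 0.0600 M | 0.00600 M |  |  |
| teal | 0.120 M | 0.00600 M | 0.0360 M |  |
| ochre | 0.0600 M | 0.0120 M |  | 20 min |

| blue run: time / min | blue run: [target] / M | green run: time / min | green run: [target] / M | teal run: time / min | teal run: [target] / M |
|---|---|---|---|---|---|
| 2.5 | 0.0062 | 2.5 | 0.0037 | 2.5 | 0.0393 |
| 5.0 | 0.0117 | 5.0 | 0.0077 | 5.0 | 0.0399 |
| 7.5 | 0.0175 | 7.5 | 0.0087 | 7.5 | 0.0394 |
| 10 | 0.0203 | 10 | 0.0100 | 10 | 0.0400 |
| 12 | 0.0239 | 12 | 0.0116 | 12 | 0.0422 |
| 15 | 0.0250 | 15 | 0.0128 | 15 | 0.0398 |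
| 18 | 0.0265 | 18 | 0.0119 | 18 | 0.0375 |
| 20 | 0.0269 | 20 | 0.0138 | 20 | 0.0386 |

(scatter of a reading: 0.001 M)

- Overall: substrate -> target, with catalyst as catalyst.
- Constant volume, constant temperature.
- What is held in complexes is read along with the free species.
- An order is taken over about fifteen percent of the charge, up and down.

- the power of [substrate] that the first rate follows, about the charge of the blue run; measure it at two percent of substrate made into target (one fixed amount of target, the same in the runs compared)
- target in the ochre run at 20 min, as a share of the substrate charged

How fast is target fed? At 7.5 min the blue run reads 14.6% of its charge and the green run 14.5%, so each minute feeds about 0.0194 /min of the substrate into target at either charge. This reckoning therefore takes the order in substrate as 1.01, a reading at equal time, not equal target, with the scatter of two readings in it.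

Why does target level off? The teal run starts at 30.0% and reads 33.3% at 10 min, although its substrate and catalyst match the blue run. Its last two readings average 0.03805 M against 0.03965 M for its first four. On that thin drift, this reckoning treats target as lost onward. Where target stands still, feed equals loss, and with about 80.6% of the teal run's substrate reckoned as remaining at 10 min, target over substrate gives 0.414, the feed-to-loss ratio: the pace at which substrate becomes target divided by the pace at which target is lost. The loss is then 0.0470 /min. For these consecutive first-order steps, the ratio puts the blue run at 20.3% at 20 min, against a reading of 22.4%.

What does more catalyst change? The blue, green and teal runs share one catalyst charge, so this reckoning assumes that each catalyst in the ochre run keeps the turnover pace read above, and that the loss stays as it was. The ratio then becomes 0.828, twice its former value, and this reckoning puts the ochre run at 33.0% at 20 min.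

The forecast, for which “the reaction looks reversible”, gives the ochre run 24.8% (23.3% to 26.3%) and the order in substrate 0.85 (0.6 to 1.1).

The ochre run gives 37.4% of its substrate charge as target at 20 min, and the order in substrate about the blue run's charge is 0.98.

catalyst + substrate ⇌ catalyst-substrate complex, settled at all times (1.480 /M); catalyst-substrate complex + catalyst → target + 2 catalyst (3090 /M/min); 2 catalyst ⇌ resting dimer, settled at all times (285.0 /M); target → decomposed product (0.05952 /min) The apparent order in catalyst early in the blue run is 1.4, not one. Carried to the ochre run, that order raises the feed-to-loss ratio to 1.07, and the same two-step reckoning gives 38.0% at 20 min.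

The earlier runs and the new flask stem from a simulated flask for an exercise; noise was put on by code.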